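**Plan**
- Retrosynthesis: C5–Br is traced back to a C5 carboxyl group (ipso-bromodecarboxylation) and C3–Br and C4–Br to C–H. The resulting 1-methylpyrrole-2,5-dicarboxylate is then cut at C2–C3 and C4–C5.
- Enabling feature: C2 and C5 both flank N1 of the pyrrole ring. One symmetrical iminodiacetate therefore supplies N1 with its methyl group, C2, C5 and both carboxyl carbons, and glyoxal supplies C3–C4.
- Forward order: diester formation, Hinsberg double aldol condensation (the only ring closes here), mono-saponification, one-pot bromodecarboxylation at C5 with bromination at C4 and C3, ester hydrolysis.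
- The C2 carboxyl stays a methyl ester until all bromine chemistry is finished, so it cannot be lost by ipso attack.
- Stereochemistry: the target is achiral and aromatic. The sp3 centres formed in the ring closure are erased by dehydration.

Key step: step 2

Assumption: glyoxal 3 is charged as its commercial solid trimer dihydrate, which should crack to the monomer (as its methanol hemiacetal) in warm methanol; equivalents are counted per glyoxal unit.

Step 1
Reactants: 1 N-methyliminodiacetic acid
Product: 2 dimethyl N-methyliminodiacetate (free base)
Conditions: SOCl2 (2.5 equiv), CH3OH, 0 °C → reflux; then sat. aq. NaHCO3, CH2Cl2 extraction, distillation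
Reagents that add atoms: methanol, CO
Why: Fischer esterification driven by anhydrous HCl from thionyl chloride in methanol, which also scavenges the water formed, should convert both carboxyl groups, and the tertiary amine has no N–H through which a lactam could form.

Step 2
Reactants: 2 dimethyl N-methyliminodiacetate; 3 glyoxal (charged as trimer dihydrate)
Product: 6 dimethyl 1-methylpyrrole-2,5-dicarboxylate, via acyclic mono-aldol adduct 4 (not isolated), via pyrrolidine-3,4-diol diester 5 (not isolated)
Conditions: glyoxal trimer dihydrate (1.1 equiv as monomer) and 2 added slowly to NaOCH3 (2.2 equiv), CH3OH, 0 °C → reflux; then conc. H2SO4 (3 equiv), CH3OH, reflux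
Reagents that add atoms: none
Why: Methoxide reversibly deprotonates one NCH2CO2CH3 arm of 2 and the enolate adds to a carbonyl of glyoxal to give 4; the second arm then enolises and its carbon attacks the remaining aldehyde in a 5-exo-trig aldol closure that forms the five-membered ring of 5, after which two eliminations of water (E1cB under base, completed under acid) aromatise the ring to 6. This is the Hinsberg condensation of an iminodiacetate diester with a 1,2-dicarbonyl compound, the nitrogen counterpart of the thiodiglycolate–glyoxal thiophene synthesis. The stereocentres of 4 and 5 arise without control and need none, since all are erased on aromatisation. The step needs chemoselectivity for the cross-aldol over Cannizzaro disproportionation and oligomerisation of glyoxal and over saponification by the liberated water: glyoxal has no α-hydrogen and can only act as the electrophile, the solid glyoxal source and an alkoxide in its own alcohol keep hydroxide low, slow addition keeps free dialdehyde scarce, and the irreversible aromatisation pulls the reversible aldol equilibria forward. No regiochemical question arises, because both partners are symmetrical and the only enolisable carbons of 2 are the two that become C2 and C5. The acidic methanol stage keeps both carboxyl groups as methyl esters, so 6 should be obtained as a single neutral compound.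

Step 3
Reactants: 6 dimethyl 1-methylpyrrole-2,5-dicarboxylate
Product: 7 5-(methoxycarbonyl)-1-methylpyrrole-2-carboxylic acid
Conditions: KOH (1.0 equiv), CH3OH/H2O, 0 → 20 °C; unreacted 6 extracted at basic pH; then 1 M HCl to pH 2–3
Reagents that add atoms: potassium hydroxide, [K+].[OH-]
Why: Mono-saponification of a symmetrical diester with one equivalent of hydroxide should stop at the half ester, because the first carboxylate is conjugated with the remaining ester through the pyrrole ring and repels hydroxide, and acid–base extraction separates recovered diester from 7.

Step 4
Reactants: 7 5-(methoxycarbonyl)-1-methylpyrrole-2-carboxylic acid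
Product: 10 methyl 3,4,5-tribromo-1-methylpyrrole-2-carboxylate, via methyl 5-bromo-1-methylpyrrole-2-carboxylate 8 (not isolated), via methyl 4,5-dibromo-1-methylpyrrole-2-carboxylate 9 (not isolated)
Conditions: Br2 (3.3 equiv), NaOAc (4 equiv), AcOH, 20 → 60 °C
Reagents that add atoms: bromine, BrBr
Why: Attack of bromine at the carboxyl-bearing α-carbon gives a σ-complex that loses CO2 (ipso-bromodecarboxylation of a pyrrole-2-carboxylic acid), after which the less deactivated ring should take bromine by electrophilic aromatic substitution at C4 and then C3, the only positions left, while the ester-bearing carbon offers no leaving group and the acetate buffer suppresses HBr-induced protodebromination.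

Step 5
Reactants: 10 methyl 3,4,5-tribromo-1-methylpyrrole-2-carboxylate
Product: 11 3,4,5-tribromo-1-methylpyrrole-2-carboxylic acid
Conditions: LiOH·H2O (3 equiv), THF/CH3OH/H2O, 40 °C; then 1 M HCl, 0 °C, to pH 2
Reagents that add atoms: lithium hydroxide, [Li+].[OH-]
Why: Saponification of the methyl ester by acyl substitution should proceed despite the flanking N-methyl and C3 bromine because three bromines make the carbonyl more electrophilic; no bromine reagent is present to attack the free acid, and cold acidification avoids protodecarboxylation.

**Compound list**
1 | N-methyliminodiacetic acid | CN(CC(=O)O)CC(=O)O | starting material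
2 | dimethyl N-methyliminodiacetate | COC(=O)CN(C)CC(=O)OC | intermediate
3 | glyoxal (charged as trimer dihydrate) | O=CC=O | starting material
4 | methyl 2-[(2-methoxy-2-oxoethyl)(methyl)amino]-3-hydroxy-4-oxobutanoate (acyclic mono-aldol adduct, diastereomer mixture) | COC(=O)CN(C)C(C(O)C=O)C(=O)OC | intermediate
5 | dimethyl 3,4-dihydroxy-1-methylpyrrolidine-2,5-dicarboxylate (diastereomer mixture) | COC(=O)C1C(O)C(O)C(C(=O)OC)N1C | intermediate
6 | dimethyl 1-methylpyrrole-2,5-dicarboxylate | COC(=O)c1ccc(C(=O)OC)n1C | intermediate
7 | 5-(methoxycarbonyl)-1-methylpyrrole-2-carboxylic acid | COC(=O)c1ccc(C(=O)O)n1C | intermediate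
8 | methyl 5-bromo-1-methylpyrrole-2-carboxylate | COC(=O)c1ccc(Br)n1C | intermediate
9 | methyl 4,5-dibromo-1-methylpyrrole-2-carboxylate | COC(=O)c1cc(Br)c(Br)n1C | intermediate
10 | methyl 3,4,5-tribromo-1-methylpyrrole-2-carboxylate | COC(=O)c1c(Br)c(Br)c(Br)n1C | intermediate
11 | 3,4,5-tribromo-1-methylpyrrole-2-carboxylic acid | Cn1c(Br)c(Br)c(Br)c1C(=O)O | target

Total step count: 5
Longest linear sequence: 5 steps

**Steps most likely to fail**

Step 2. Glyoxal may be consumed by Cannizzaro disproportionation and base-induced oligomerisation faster than the weakly acidic α-amino ester enolises, so that little ring closure takes place. The fallback keeps the same two ring bonds but raises the oxidation level of the two-carbon partner. It sets out from 2, which is condensed with dimethyl oxalate (NaOCH3, CH3OH, reflux) in a double Claisen-type Hinsberg reaction to give dimethyl 3,4-dihydroxy-1-methylpyrrole-2,5-dicarboxylate F1. Tf2O and pyridine in CH2Cl2 at 0 °C would convert this into dimethyl 1-methyl-3,4-bis(trifluoromethylsulfonyloxy)pyrrole-2,5-dicarboxylate F2. Palladium-catalysed transfer hydrogenolysis of both triflates (Pd(OAc)2, PPh3, HCO2H, Et3N, DMF, 70 °C) returns to the route at 6.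

Step 4. Ring bromination at C3 and C4 may outpace ipso attack, leaving a doubly deactivated acid that loses CO2 only sluggishly, so that mixtures of partly brominated acids and esters result. The fallback separates loss of the carboxyl group from bromination. It sets out from 7, which is protodecarboxylated (catalytic Cu2O, 1,10-phenanthroline, NMP/quinoline, 170 °C) to methyl 1-methylpyrrole-2-carboxylate F3. Exhaustive electrophilic bromination of the three free ring positions (Br2, 3.3 equiv, NaOAc, AcOH, 20 → 60 °C) then rejoins the route at 10.

Step 3. The second ester may be cleaved at a rate close to the first, giving a statistical mixture of diester, half ester and diacid. The fallback breaks the symmetry by halogen–metal exchange instead of by hydrolysis. It sets out from 6, which is fully saponified (excess NaOH, aq. CH3OH, reflux, then HCl) to 1-methylpyrrole-2,5-dicarboxylic acid F4. Excess bromine (4.5 equiv, NaOAc, AcOH) should effect twofold ipso-bromodecarboxylation and bromination at C3 and C4 to give 2,3,4,5-tetrabromo-1-methylpyrrole F5. One equivalent of n-BuLi in THF at −78 °C exchanges one of the two equivalent α-bromines to give (3,4,5-tribromo-1-methylpyrrol-2-yl)lithium F6, and carboxylation with dry CO2 followed by dilute HCl returns to the route at the target 11.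

**Further compounds**
F1 | step 2 | dimethyl 3,4-dihydroxy-1-methylpyrrole-2,5-dicarboxylate | COC(=O)c1c(O)c(O)c(C(=O)OC)n1C
F2 | step 2 | dimethyl 1-methyl-3,4-bis(trifluoromethylsulfonyloxy)pyrrole-2,5-dicarboxylate | COC(=O)c1c(OS(=O)(=O)C(F)(F)F)c(OS(=O)(=O)C(F)(F)F)c(C(=O)OC)n1C
F3 | step 4 | methyl 1-methylpyrrole-2-carboxylate | COC(=O)c1cccn1C
F4 | step 3 | 1-methylpyrrole-2,5-dicarboxylic acid | Cn1c(C(=O)O)ccc1C(=O)O
F5 | step 3 | 2,3,4,5-tetrabromo-1-methylpyrrole | Cn1c(Br)c(Br)c(Br)c1Br
F6 | step 3 | (3,4,5-tribromo-1-methylpyrrol-2-yl)lithium | [Li]c1c(Br)c(Br)c(Br)n1C
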